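The ratio of Q charged in Thursday's run to that in Saturday's is 4.92, with J the same in both. You need to find how far L follows that ratio, and how far Thursday's run still has to climb.

common to all: J 0.20 M

|  | Q | remark | time |
|---|---|---|---|
| Saturday's | 0.12 M | run made earlier |  |
| Thursday's | 0.59 M | run made earlier |  |
| south-west | 0.100 M |  | 6.0 h |
| east | 0.200 M |  | 6.0 h |
| south-east | 0.500 M |  | 6.0 h |

| Saturday's: time / h | Saturday's: L / % | Thursday's: time / h | Thursday's: L / % |
|---|---|---|---|
| 1.00 | 1.2 | 0.333 | 0.7 |
| 2.00 | 0 | 0.833 | 3.0 |
| 3.00 | 0 | 2.00 | 9.4 |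
| 4.00 | 1.9 | 4.00 | 15.3 |

(readings scatter by 0.5 percentage points)



* how much L is there at the end, in percent of the J charged: for each flask in turn (south-west, east, south-east)

1. Take the times both runs share, 2.00 h and 4.00 h. L summed over them is 1.90% on Saturday and 24.7% on Thursday. Dividing the logarithm of their ratio by that of the Q ratio gives 1.61. Call this the Q-power: the exponent that turns a ratio of Q charges into a ratio of L at equal times, the apparent order in Q.

2. But Saturday's sum of 1.90% carries a scatter of 0.71 percentage points. Moved by one standard deviation either way, it gives a Q-power of 1.41 or 1.90.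

3. Now the end. Thursday's L gained 9.4% up to 2.00 h, then 5.9 points by 4.00 h, so the second gain was 0.628 of the first. I let the next gain shrink alike and take 19.0% for Thursday's run at 6.0 h. The objection is the early lag: Thursday's L rose more slowly up to 0.333 h than between 0.833 h and 2.00 h, so the first gain may be held down and this figure may be high.

4. Scaling 19.0% by the Q-power, I commit to 1.09%, 3.33% and 14.6%. Does the doubt in step 2 matter? South-west spans 0.649% to 1.55%, but south-east spans just 13.9% to 15.0%.

5. The forecast says 1%, 3% and 12%, holding that “the dependence on Q is roughly second order”, and its south-east figure lies below mine.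

The flasks give 1.09%, 3.60% and 13.8%.

    J + Z → D (k = 9.08 × 10⁻⁴ /M/s)
    Z + Q ⇌ G + L (K = 0.320, k = 1.68 × 10⁻⁴ /M/s)
    J + Q ⇌ G + Z (K = 0.990, k = 1.87 × 10⁻⁴ /M/s)

Beside L, the intermediate Z stands at the end at 5.58% in south-west and 19.2% in south-east. Read between those two flasks, the Q-power comes to 1.58, against my 1.61. Carried from south-west to the east flask, 1.61 turns 1.09% into 3.33%, and east stands at 3.60%.

Readings and results were computed for substances that don't exist, noise included.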